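# Proposed synthesis of CNP0194625.1 by photodimerisation of a labdatriene and ring expansion of the resulting divinylcyclobutane

## Structural features

The target is a C40 diol made of two identical labdane halves. Each half is a trans-decalin (rings A and B, rings A′ and B′) with an exocyclic 8(17)-methylene, an axial methyl on C10 and a quaternary C4 that bears an axial methyl and the equatorial hydroxymethyl group C18. The halves are joined through a cyclohexene, ring C, built from C14, C15, C15′, C14′, C13′ and C12′, with the ring alkene at C13′=C14′. C14 carries the (E)-trisubstituted alkene C12=C13, which leads through C11 to C9; C12′ carries the methylene C11′, which leads to C9′. Each decalin has four stereocentres in a row (C4, C5, C10, C9; 4R,5R,9S,10R), and ring C adds the adjacent pair C14/C12′, cis and (14S,12′S). The fragile elements are the two exocyclic methylenes (acid moves them into the ring), the allylic C–H bonds between the alkenes, and the geometry of C12=C13; the neopentyl alcohols are robust. The real difficulty is that C14 and C12′ are insulated from every decalin stereocentre by methylene groups, so the molecule gives no guidance for these two centres, while eight further stereocentres must be made twice in one absolute sense. Ring C has the constitution of a [4+2] dimer of (E)-labda-8(17),12,14-trien-18-ol, and the key step exploits this: it bonds the unsubstituted termini C15 and C15′ and, temporarily, C14 to C14′ in a cyclobutane whose strain later pays for moving that bond from C14′ to C12′.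

## Logic of the disconnections

Chain atoms of acyclic compounds are numbered as the labdane carbons they become.

- **32 from 31.** The two O–Si bonds at C18 and C18′ are cut. The hydroxyls stay masked until the end because a nickel-mediated ring expansion (the fallback for step 19) would not tolerate protic groups, and the silyl group is already present from step 10. There is no gain in skeleton. The demand is a desilylation that leaves four alkenes alone.

- **31 from 30.** The bond C14–C12′ is cut and C14–C14′ is put in its place. This trades the two uncontrollable ring C stereocentres for two cyclobutane centres that need no control, because both are erased again, and it gives the symmetric connectivity of a head-to-head dimer. The forward 1,3-shift must reclose at C12′ and not at C14′, place the two substituents cis and choose one face. It competes with cleavage to two molecules of 29 and with a [3,3] shift to an eight-membered ring.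

- **30 from two molecules of 29.** C15–C15′ and C14–C14′ are cut. This is the only cut that halves the molecule, so every decalin stereocentre is made once. The forward step must excite the conjugated diene only, couple head to head, close the four-membered ring trans and keep the C12=C13 geometry as far as possible.

- **29 from 26 and 27; 26 from 24 and 25.** C14=C15 and then C12=C13 are cut. The side chain shrinks to a two-carbon aldehyde, and the E geometry comes from a stabilised ylide. The demand is E selectivity without migration of the 8(17)-alkene.

- **24 back to 20 through 23, 22 and 21.** No C–C bond is cut: the oxidation level at C12 is adjusted, the C12 silyl ether is restored and a C3–O bond is reintroduced. The 3-oxygen is the price of using an epoxide to start the ring closure and to carry the absolute configuration. The forward demands are a radical deoxygenation at a hindered secondary carbon and cleavage of one silyl ether in the presence of the other.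

- **20 from 19.** C4–C5 and C9–C10 are cut. Both rings and the centres C4, C5, C9 and C10 then come from an acyclic chain with one defined epoxide. The forward step needs chair–chair folding, ionisation at C4 despite the neighbouring silyloxymethyl group, termination by the allylsilane only and a silent C12 oxygen.

- **19 from 18 from 17.** The O–Si bond at C18 and then both oxirane C–O bonds are cut, which leads to an achiral trienol. The absolute configuration comes from the catalyst. The demand is a free (E)-allylic alcohol and inert remote alkenes.

- **17 from 16; 16 from 13 and 14.** The C18 ester level is restored and C3=C4 is cut, removing the terminal three-carbon unit. The demand is E geometry, because C18 must end up equatorial.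

- **13 from 12; 12 from 10 and 5; 10 from 8 and 9.** C1–C2 is cut in a [3,3] sense, which moves the alkene out of C5=C10, and then C5–C10 is cut. The sigmatropic step sets the E geometry. The demand is a chair transition state with the long chain equatorial.

- **8 from 7; 7 from 4 and 5; 4 from 1 and 2.** C6–C7 is cut in the same [3,3] sense and then C8–C9 is cut. Silicon is in place from the start, and the rearrangement fixes the Z-allylsilane geometry. The demand is that the allylsilane survives weak acid at 135 °C.

## Other disconnections considered

**Alternative 1:** Ring C is cut at C12′–C13′ and C14–C15 and assembled first, on its own. In the forward direction diene A1 would add to butenolide A2 in a Diels–Alder reaction on the face away from the menthyloxy group. This would give the cis-fused lactone acetal A3, in which the lactone carbonyl carbon is C13, the acetal carbon is C11′ and the silyl enol ether lies at C14′=C15′.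

- In its favour: a concerted, auxiliary-directed cycloaddition fixes C14 and C12′ cis and in one absolute sense from cheap partners. On control of exactly the two centres that the chosen plan leaves to separation, this alternative is the better one.
- Against it here: A3 holds only 9 of the 40 carbons. The ring alkene still has to be moved to C13′=C14′ (hydrolysis of the enol ether, triflation toward the more substituted side, reduction). The (E)-C12=C13 alkene has to be grown from the lactone carbonyl, and the two decalin halves have to be attached one after the other, the second through C11′–C9′ at a ring stereocentre.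
- Comparison: mechanistically it is the more predictable plan (closed-shell pericyclic step against a diradical sequence). Structurally it makes no use of the identity of the two halves. In step count it would need two separate decalin campaigns plus roughly a dozen steps of editing and coupling, against three steps after one monomer in the chosen plan.

**Alternative 2:** The four decalin bonds C4–C5, C9–C10, C4′–C5′ and C9′–C10′ are cut and ring C is left intact. Forward, MeAlCl2 would open both terminal epoxides of the bis(epoxy allylsilane) A4. Each arm would fold chair–chair and end by loss of silicon, giving A5, the 3,3′-dihydroxy target as its 18,18′-bis(silyl ether).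

- In its favour: ring C and its two stereocentres are settled in a small molecule before anything else, and four rings and eight decalin stereocentres arrive in one operation. In its use of the twofold repetition of the target it is the equal of the chosen plan, and in the timing of the ring C problem it is the better.
- Against it: the cascade must succeed twice in one molecule, so every leak (monocyclic products, wrong folding, five-membered ring A) counts twice. The C12=C13 and C13′=C14′ alkenes lie within five- or six-membered-ring reach of the cations at C8 and C8′ and can compete with loss of silicon, a hazard the chosen plan avoids by cyclising before these alkenes exist. Two 3-hydroxyls must be removed afterwards. A4 is long to make: its ring C portion must be enantiopure and carry two differently attached arms, each with a (Z)-allylsilane and an epoxide.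
- Comparison: the single cyclisation event is the same as step 11 of the chosen route, so the two plans are equal in the chemistry they trust for the decalins. The chosen plan should be shorter, because it prepares one arm and lets dimerisation supply the core.

**Alternative 3:** The C14–C12′ bond is cut in a [3,3] sense. Forward, the δ-lactone A6, whose carbinol carbon is C14′ and carries the (E)-alkenyl group leading to the second decalin, would be enolised and O-silylated. It would rearrange through the boat transition state that the ring imposes, which forms C14–C12′, places the ring alkene at C13′=C14′ and delivers the cis acid A7 with the carboxyl carbon as C13.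

- In its favour: one carbinol stereocentre is transferred to both C14 and C12′, cis is enforced by the boat and the alkene position is unambiguous. On stereocontrol in ring C this plan is better than the chosen one, and it shares the decalin building block with it.
- Against it here: A6 needs an enantio-defined carbinol next to an (E)-trisubstituted alkene. After the rearrangement the second decalin must still be joined at C13 by a ketone olefination that has to create the (E)-C12=C13 alkene, a type of olefination with weak geometric control. The chosen plan makes that alkene early from an aldehyde and a stabilised ylide.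
- Comparison: a closed-shell sigmatropic shift with chirality transfer is more reliable than photodimerisation followed by a diradical ring expansion. In step count it needs two decalin units, as the chosen plan does, plus the lactone construction and the late olefination, roughly eight to ten steps more.

Key step: step 18

Remark on the structures: the monomer is the 18-ol (hydroxymethyl equatorial at C4, trans to the C10 methyl), so the oxygen must sit on the (E)-terminus of the acyclic chain. Ring C of the target is cis-(14S,12′S), and the cyclobutane is the trans head-to-head isomer.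

Remark on the precursor: 29 and 30 have the skeletons of (E)-labda-8(17),12,14-trien-18-ol and of its trans head-to-head cyclobutane dimer, with the C18 oxygen carried as the tert-butyldiphenylsilyl ether from step 10 to step 20. This costs no step, keeps protic groups away from a nickel-mediated ring expansion and gives every intermediate a UV handle. Any minor enantiomer of 29 ends up almost entirely in heterochiral dimers, which are diastereomers and are removed with the other isomers.

Assumption: 1, 2, 5, 9, 14, 25 and 27 are bought.

## Route

Step 1
Reactants: 1 3-[(tert-butyldimethylsilyl)oxy]propanal; 2 (2-bromoallyl)trimethylsilane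
Product: 4 rac-5-[(tert-butyldimethylsilyl)oxy]-2-[(trimethylsilyl)methyl]pent-1-en-3-ol, via [1-(trimethylsilylmethyl)vinyl]magnesium bromide 3 (not isolated)
Conditions: 2, Mg, THF, 40 °C; then 1, −78 → 0 °C; aq. NH4Cl
Reagents that add atoms: none
Why: Grignard addition of a 2-metallated allylsilane to the aldehyde forms C8–C9 and places silicon on C17 from the outset; the carbinol centre is left racemic because it becomes sp2 in step 2.

Step 2
Reactants: 4 rac-5-[(tert-butyldimethylsilyl)oxy]-2-[(trimethylsilyl)methyl]pent-1-en-3-ol; 5 triethyl orthoacetate
Product: 7 ethyl (4Z)-7-[(tert-butyldimethylsilyl)oxy]-4-[(trimethylsilyl)methyl]hept-4-enoate, via O-allyl O-ethyl ketene acetal 6 (not isolated)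
Conditions: 5 (excess), EtCO2H (cat.), 135 °C, EtOH distilled off
Reagents that add atoms: none
Why: Johnson–Claisen rearrangement: exchange with the ortho ester and loss of ethanol give ketene acetal 6, which rearranges through a chair with the CH2CH2OSi chain equatorial, so that C11 ends up trans to the new C7 and cis to CH2SiMe3 (the Z-allylsilane geometry that later gives the equatorial C9 side chain). The weak acid and the absence of water should leave the allylsilane and the silyl ether intact.

Step 3
Reactants: 7 ethyl (4Z)-7-[(tert-butyldimethylsilyl)oxy]-4-[(trimethylsilyl)methyl]hept-4-enoate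
Product: 8 (4Z)-7-[(tert-butyldimethylsilyl)oxy]-4-[(trimethylsilyl)methyl]hept-4-enal
Conditions: iBu2AlH (1.05 equiv), CH2Cl2, −78 °C; aq. potassium sodium tartrate
Reagents that add atoms: none
Why: Partial reduction of an unhindered ethyl ester by iBu2AlH at low temperature stops at the aluminium hemiacetal, which releases the aldehyde on work-up; no stereocentre is involved.

Step 4
Reactants: 8 (4Z)-7-[(tert-butyldimethylsilyl)oxy]-4-[(trimethylsilyl)methyl]hept-4-enal; 9 isopropenylmagnesium bromide
Product: 10 rac-(6Z)-9-[(tert-butyldimethylsilyl)oxy]-2-methyl-6-[(trimethylsilyl)methyl]nona-1,6-dien-3-ol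
Conditions: THF, −78 → 0 °C; aq. NH4Cl
Reagents that add atoms: none
Why: Grignard addition to the aldehyde forms C5–C10 and installs the 2-methylallylic alcohol for the second sigmatropic step; the carbinol centre is again racemic and is destroyed in step 5.

Step 5
Reactants: 10 rac-(6Z)-9-[(tert-butyldimethylsilyl)oxy]-2-methyl-6-[(trimethylsilyl)methyl]nona-1,6-dien-3-ol; 5 triethyl orthoacetate
Product: 12 ethyl (4E,8Z)-11-[(tert-butyldimethylsilyl)oxy]-4-methyl-8-[(trimethylsilyl)methyl]undeca-4,8-dienoate, via O-allyl O-ethyl ketene acetal 11 (not isolated)
Conditions: 5 (excess), EtCO2H (cat.), 135 °C, EtOH distilled off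
Reagents that add atoms: none
Why: Second Johnson–Claisen rearrangement via ketene acetal 11: the chair with the long chain equatorial gives the (E)-C5=C10 alkene, the standard outcome for 2-methylallylic secondary alcohols, and forms C1–C2.

Step 6
Reactants: 12 ethyl (4E,8Z)-11-[(tert-butyldimethylsilyl)oxy]-4-methyl-8-[(trimethylsilyl)methyl]undeca-4,8-dienoate
Product: 13 (4E,8Z)-11-[(tert-butyldimethylsilyl)oxy]-4-methyl-8-[(trimethylsilyl)methyl]undeca-4,8-dienal
Conditions: iBu2AlH (1.05 equiv), CH2Cl2, −78 °C; aq. potassium sodium tartrate
Reagents that add atoms: none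
Why: Same controlled ester-to-aldehyde reduction as in step 3.

Step 7
Reactants: 13 (4E,8Z)-11-[(tert-butyldimethylsilyl)oxy]-4-methyl-8-[(trimethylsilyl)methyl]undeca-4,8-dienal; 14 triethyl 2-phosphonopropionate
Product: 16 ethyl (2E,6E,10Z)-13-[(tert-butyldimethylsilyl)oxy]-2,6-dimethyl-10-[(trimethylsilyl)methyl]trideca-2,6,10-trienoate, via sodium phosphonate carbanion 15 (not isolated)
Conditions: 14, NaH, THF, 0 °C; then 13, 0 °C → rt
Reagents that add atoms: none
Why: Horner–Wadsworth–Emmons olefination forms C3=C4; the stabilised carbanion 15 adds reversibly, so the (E)-ester with C18 trans to C2 should predominate, and any Z isomer is removed at the alcohol stage.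

Step 8
Reactants: 16 ethyl (2E,6E,10Z)-13-[(tert-butyldimethylsilyl)oxy]-2,6-dimethyl-10-[(trimethylsilyl)methyl]trideca-2,6,10-trienoate
Product: 17 (2E,6E,10Z)-13-[(tert-butyldimethylsilyl)oxy]-2,6-dimethyl-10-[(trimethylsilyl)methyl]trideca-2,6,10-trien-1-ol
Conditions: iBu2AlH (2.5 equiv), CH2Cl2, −78 → −20 °C; aq. potassium sodium tartrate
Reagents that add atoms: none
Why: 1,2-Reduction of the conjugated ester by excess iBu2AlH gives the (E)-allylic alcohol needed for the directed epoxidation; silyl ether and allylsilane are inert to the hydride.

Step 9
Reactants: 17 (2E,6E,10Z)-13-[(tert-butyldimethylsilyl)oxy]-2,6-dimethyl-10-[(trimethylsilyl)methyl]trideca-2,6,10-trien-1-ol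
Product: 18 {(2S,3S)-3-[(3E,7Z)-10-[(tert-butyldimethylsilyl)oxy]-3-methyl-7-[(trimethylsilyl)methyl]deca-3,7-dien-1-yl]-2-methyloxiran-2-yl}methanol
Conditions: Ti(OiPr)4 (10 mol %), L-(+)-diethyl tartrate (12 mol %), tBuOOH, 4 Å MS, CH2Cl2, −20 °C
Reagents that add atoms: tert-butyl hydroperoxide, CC(C)(C)OO
Why: Sharpless asymmetric epoxidation: the catalyst formed from Ti(OiPr)4 and the tartrate binds the allylic alcohol and delivers oxygen to one face of C3=C4; with L-(+)-diethyl tartrate an (E)-2-methylalk-2-en-1-ol gives the (2S,3S)-epoxide, that is 3S at the future carbinol carbon, the sense required for the normal labdane series. The other three alkenes carry no directing hydroxyl and should not be epoxidised.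

Step 10
Reactants: 18 {(2S,3S)-3-[(3E,7Z)-10-[(tert-butyldimethylsilyl)oxy]-3-methyl-7-[(trimethylsilyl)methyl]deca-3,7-dien-1-yl]-2-methyloxiran-2-yl}methanol
Product: 19 tert-butyl({(2S,3S)-3-[(3E,7Z)-10-[(tert-butyldimethylsilyl)oxy]-3-methyl-7-[(trimethylsilyl)methyl]deca-3,7-dien-1-yl]-2-methyloxiran-2-yl}methoxy)diphenylsilane
Conditions: tBuPh2SiCl, imidazole, CH2Cl2, 0 °C → rt
Reagents that add atoms: tert-butyl(chloro)diphenylsilane, CC(C)(C)[Si](Cl)(c1ccccc1)c1ccccc1
Why: Silylation of the primary alcohol; the bulky, weakly basic silyl ether keeps the C18 oxygen from binding the Lewis acid or taking part in the epoxide opening, and it stays on until the last step.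

Step 11
Reactants: 19 tert-butyl({(2S,3S)-3-[(3E,7Z)-10-[(tert-butyldimethylsilyl)oxy]-3-methyl-7-[(trimethylsilyl)methyl]deca-3,7-dien-1-yl]-2-methyloxiran-2-yl}methoxy)diphenylsilane
Product: 20 (3S,4R,5R,9S,10R)-12-[(tert-butyldimethylsilyl)oxy]-18-[(tert-butyldiphenylsilyl)oxy]-13,14,15,16-tetranorlabd-8(17)-en-3-ol (3β-OH)
Conditions: MeAlCl2 (1.5 equiv), CH2Cl2, −78 °C; aq. NaHCO3
Reagents that add atoms: none
Why: Lewis acid initiated epoxy-polyene bicyclisation with allylsilane termination: MeAlCl2 activates the oxirane, C5=C10 attacks C4 with inversion, C8=C9 attacks C10 through a chair–chair fold, and the β-silyl cation at C8 loses the silyl group to leave only the 8(17)-methylene. C3 keeps the epoxide configuration (equatorial OH), the E-substituent of the oxirane (C18) becomes equatorial at C4, the (E)-C5=C10 alkene gives the trans ring fusion (5α-H, 10β-CH3) and the Z-allylsilane gives the equatorial C9 side chain, so all five stereocentres follow from the one epoxide.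

Step 12
Reactants: 20 (3S,4R,5R,9S,10R)-12-[(tert-butyldimethylsilyl)oxy]-18-[(tert-butyldiphenylsilyl)oxy]-13,14,15,16-tetranorlabd-8(17)-en-3-ol
Product: 21 O-[(3S,4R,5R,9S,10R)-12-[(tert-butyldimethylsilyl)oxy]-18-[(tert-butyldiphenylsilyl)oxy]-13,14,15,16-tetranorlabd-8(17)-en-3-yl] 1H-imidazole-1-carbothioate
Conditions: 1,1′-thiocarbonyldiimidazole, DMAP (cat.), PhMe, 90 °C
Reagents that add atoms: 1,1′-thiocarbonyldiimidazole, S=C(n1ccnc1)n1ccnc1
Why: Thioacylation of the hindered secondary alcohol under neutral conditions (first half of the Barton–McCombie deoxygenation); no alkoxide is formed, so the neighbouring silyl ether cannot migrate.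

Step 13
Reactants: 21 O-[(3S,4R,5R,9S,10R)-12-[(tert-butyldimethylsilyl)oxy]-18-[(tert-butyldiphenylsilyl)oxy]-13,14,15,16-tetranorlabd-8(17)-en-3-yl] 1H-imidazole-1-carbothioate
Product: 22 (4R,5R,9S,10R)-12-[(tert-butyldimethylsilyl)oxy]-18-[(tert-butyldiphenylsilyl)oxy]-13,14,15,16-tetranorlabd-8(17)-ene
Conditions: Bu3SnH, AIBN (cat.), PhMe, 110 °C
Reagents that add atoms: none
Why: Barton–McCombie radical deoxygenation: the stannyl radical adds to sulfur, the C3–O bond fragments and the secondary C3 radical is reduced by Bu3SnH; the C3 stereocentre disappears and the radical has no alkene within reach for cyclisation.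

Step 14
Reactants: 22 (4R,5R,9S,10R)-12-[(tert-butyldimethylsilyl)oxy]-18-[(tert-butyldiphenylsilyl)oxy]-13,14,15,16-tetranorlabd-8(17)-ene
Product: 23 (4R,5R,9S,10R)-18-[(tert-butyldiphenylsilyl)oxy]-13,14,15,16-tetranorlabd-8(17)-en-12-ol
Conditions: PPTS (cat.), EtOH, 45 °C
Reagents that add atoms: none
Why: Acid-catalysed solvolysis distinguishes the unhindered primary tert-butyldimethylsilyl ether at C12 from the neopentyl tert-butyldiphenylsilyl ether at C18, which cleaves far more slowly; the conditions are too mild to move the exocyclic alkene.

Step 15
Reactants: 23 (4R,5R,9S,10R)-18-[(tert-butyldiphenylsilyl)oxy]-13,14,15,16-tetranorlabd-8(17)-en-12-ol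
Product: 24 (4R,5R,9S,10R)-18-[(tert-butyldiphenylsilyl)oxy]-13,14,15,16-tetranorlabd-8(17)-en-12-al
Conditions: Dess–Martin periodinane, CH2Cl2, 0 °C → rt
Reagents that add atoms: none
Why: Dess–Martin oxidation of the primary alcohol to the aldehyde under near-neutral conditions; C9 is β to the carbonyl and cannot epimerise.

Step 16
Reactants: 24 (4R,5R,9S,10R)-18-[(tert-butyldiphenylsilyl)oxy]-13,14,15,16-tetranorlabd-8(17)-en-12-al; 25 2-(triphenylphosphoranylidene)propanal
Product: 26 (12E)-18-[(tert-butyldiphenylsilyl)oxy]-15-norlabda-8(17),12-dien-14-al
Conditions: PhMe, 90 °C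
Reagents that add atoms: none
Why: Wittig olefination with a formyl-stabilised ylide forms C12=C13 and gives the (E)-2-methyl enal directly (C11 trans to C14), because the stabilised ylide reacts under thermodynamic control; the product enal is less electrophilic than 24, which limits a second condensation.

Step 17
Reactants: 26 (12E)-18-[(tert-butyldiphenylsilyl)oxy]-15-norlabda-8(17),12-dien-14-al; 27 methyltriphenylphosphonium bromide
Product: 29 (12E)-18-[(tert-butyldiphenylsilyl)oxy]labda-8(17),12,14-triene, via methylenetriphenylphosphorane 28 (not isolated)
Conditions: 27, KOtBu, THF, 0 °C; then 26, 0 °C → rt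
Reagents that add atoms: none
Why: Wittig methylenation: ylide 28 adds 1,2 to the enal, forms C14=C15 and completes the (E)-diene without touching C12=C13; 29 is the tert-butyldiphenylsilyl ether of (E)-labda-8(17),12,14-trien-18-ol.

Step 18
Reactants: 29 (12E)-18-[(tert-butyldiphenylsilyl)oxy]labda-8(17),12,14-triene (two molecules)
Product: 30 trans-(14R,14′R) head-to-head cyclobutane dimer of 29 (new bonds C15–C15′ and C14–C14′; C12=C13 and C12′=C13′ both E; 18,18′-bis-O-tert-butyldiphenylsilyl)
Conditions: Ph2CO (0.2 equiv), PhH (degassed, 29 at ca. 1 M), hν 350–366 nm (Pyrex), 15 °C, partial conversion, unreacted 29 recycled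
Reagents that add atoms: none
Why: Benzophenone (triplet energy about 69 kcal/mol) absorbs the light and passes its triplet energy to the conjugated diene of 29 (about 58–60 kcal/mol) but not to the isolated 8(17)-methylene or to the arenes on silicon, so only C12–C15 is excited. The diene triplet bonds through its unsubstituted terminus C15 to C15′ of a ground-state molecule, which gives a triplet 1,4-diradical whose radical centres C14 and C14′ are both allylic (delocalised to C12 and C12′). After intersystem crossing the diradical collapses by radical recombination at C14–C14′, a four-membered ring closure of a 1,4-diradical; this is the established course of the triplet-sensitised dimerisation of buta-1,3-diene and isoprene to 1,2-divinylcyclobutanes. The two new stereocentres C14 and C14′ are set in this recombination: the two 1-methylalkenyl groups avoid each other and should end up trans, whereas the remote decalins exert no facial control, so 30 is expected together with its (14S,14′S) trans diastereomer, which is equally usable because both centres are erased in step 19. Head-to-head regiochemistry is required and is secured by the substrate, since C15 is the only unhindered terminus and C15–C15′ bonding is the only mode that leaves two allylic radicals. Four- rather than six- or eight-membered closure is required and is favoured by the high-energy sensitiser, which excites the s-trans diene and so produces transoid allyl radicals that cannot reach C12′ without rotation. High concentration lets bimolecular capture outrun unimolecular decay, and the pent-4-enyl relationship between C12 and the C8=C17 alkene offers only slow 4-exo or 5-endo intramolecular closure. The known weakness is E/Z equilibration of C12=C13 in the triplet, which is met by partial conversion and recycling of 29.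

Step 19
Reactants: 30 trans-(14R,14′R) head-to-head cyclobutane dimer of 29
Product: 31 cis-(14S,12′S)-cyclohexene dimer (ring C: C14–C15–C15′–C14′=C13′–C12′; C12=C13 E; 18,18′-bis-O-tert-butyldiphenylsilyl ether of the target)
Conditions: mesitylene (degassed), BHT (cat.), 175–180 °C, sealed tube; chromatography on AgNO3-impregnated SiO2
Reagents that add atoms: none
Why: Thermal 1,3-shift (vinylcyclobutane to cyclohexene rearrangement, as in the conversion of trans-1,2-divinylcyclobutane into 4-vinylcyclohexene): the strained, doubly allylic C14–C14′ bond homolyses, one allyl unit turns about C13′–C14′ and the diradical recloses between C14 and C12′. C14 and C12′ are formed without bias from the remote decalins, so 31 is expected together with its ring C diastereomers and is enriched by argentation chromatography; either trans-cyclobutane diastereomer from step 18 feeds the same diradical.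

Step 20
Reactants: 31 cis-(14S,12′S)-cyclohexene dimer (18,18′-bis-O-tert-butyldiphenylsilyl ether of the target)
Product: 32 CNP0194625.1, (14S,12′S)-bis-labdane-18,18′-diol
Conditions: Bu4NF, THF, rt → 45 °C; preparative HPLC
Reagents that add atoms: none
Why: Fluoride cleavage of both silyl ethers, driven by Si–F bond formation, releases the diol; no stereocentre or alkene is affected, and the final HPLC removes residual ring C isomers.

## Compound list

1 | 3-[(tert-butyldimethylsilyl)oxy]propanal | O=CCCO[Si](C)(C)C(C)(C)C | starting material
2 | (2-bromoallyl)trimethylsilane | C=C(Br)C[Si](C)(C)C | starting material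
3 | [1-(trimethylsilylmethyl)vinyl]magnesium bromide | C=C([Mg]Br)C[Si](C)(C)C | intermediate (not isolated)
4 | rac-5-[(tert-butyldimethylsilyl)oxy]-2-[(trimethylsilyl)methyl]pent-1-en-3-ol | C=C(C[Si](C)(C)C)C(O)CCO[Si](C)(C)C(C)(C)C | intermediate
5 | triethyl orthoacetate | CC(OCC)(OCC)OCC | starting material
6 | O-allyl O-ethyl ketene acetal of 4 | C=C(OCC)OC(CCO[Si](C)(C)C(C)(C)C)C(=C)C[Si](C)(C)C | intermediate (not isolated)
7 | ethyl (4Z)-7-[(tert-butyldimethylsilyl)oxy]-4-[(trimethylsilyl)methyl]hept-4-enoate | CCOC(=O)CC/C(C[Si](C)(C)C)=C/CCO[Si](C)(C)C(C)(C)C | intermediate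
8 | (4Z)-7-[(tert-butyldimethylsilyl)oxy]-4-[(trimethylsilyl)methyl]hept-4-enal | O=CCC/C(C[Si](C)(C)C)=C/CCO[Si](C)(C)C(C)(C)C | intermediate
9 | isopropenylmagnesium bromide | C=C(C)[Mg]Br | starting material
10 | rac-(6Z)-9-[(tert-butyldimethylsilyl)oxy]-2-methyl-6-[(trimethylsilyl)methyl]nona-1,6-dien-3-ol | C=C(C)C(O)CC/C(C[Si](C)(C)C)=C/CCO[Si](C)(C)C(C)(C)C | intermediate
11 | O-allyl O-ethyl ketene acetal of 10 | C=C(OCC)OC(CC/C(C[Si](C)(C)C)=C/CCO[Si](C)(C)C(C)(C)C)C(C)=C | intermediate (not isolated)
12 | ethyl (4E,8Z)-11-[(tert-butyldimethylsilyl)oxy]-4-methyl-8-[(trimethylsilyl)methyl]undeca-4,8-dienoate | CCOC(=O)CC/C(C)=C/CC/C(C[Si](C)(C)C)=C/CCO[Si](C)(C)C(C)(C)C | intermediate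
13 | (4E,8Z)-11-[(tert-butyldimethylsilyl)oxy]-4-methyl-8-[(trimethylsilyl)methyl]undeca-4,8-dienal | O=CCC/C(C)=C/CC/C(C[Si](C)(C)C)=C/CCO[Si](C)(C)C(C)(C)C | intermediate
14 | triethyl 2-phosphonopropionate | CCOC(=O)C(C)P(=O)(OCC)OCC | starting material
15 | sodium salt of the carbanion of 14 | CCOC(=O)[C-](C)P(=O)(OCC)OCC.[Na+] | intermediate (not isolated)
16 | ethyl (2E,6E,10Z)-13-[(tert-butyldimethylsilyl)oxy]-2,6-dimethyl-10-[(trimethylsilyl)methyl]trideca-2,6,10-trienoate | CCOC(=O)/C(C)=C/CC/C(C)=C/CC/C(C[Si](C)(C)C)=C/CCO[Si](C)(C)C(C)(C)C | intermediate
17 | (2E,6E,10Z)-13-[(tert-butyldimethylsilyl)oxy]-2,6-dimethyl-10-[(trimethylsilyl)methyl]trideca-2,6,10-trien-1-ol | OC/C(C)=C/CC/C(C)=C/CC/C(C[Si](C)(C)C)=C/CCO[Si](C)(C)C(C)(C)C | intermediate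
18 | {(2S,3S)-3-[(3E,7Z)-10-[(tert-butyldimethylsilyl)oxy]-3-methyl-7-[(trimethylsilyl)methyl]deca-3,7-dien-1-yl]-2-methyloxiran-2-yl}methanol | OC[C@]1(C)O[C@H]1CC/C(C)=C/CC/C(C[Si](C)(C)C)=C/CCO[Si](C)(C)C(C)(C)C | intermediate
19 | tert-butyldiphenylsilyl ether of 18 | CC(C)(C)[Si](OC[C@]1(C)O[C@H]1CC/C(C)=C/CC/C(C[Si](C)(C)C)=C/CCO[Si](C)(C)C(C)(C)C)(c1ccccc1)c1ccccc1 | intermediate
20 | (3S,4R,5R,9S,10R)-12-[(tert-butyldimethylsilyl)oxy]-18-[(tert-butyldiphenylsilyl)oxy]-13,14,15,16-tetranorlabd-8(17)-en-3-ol | CC(C)(C)[Si](C)(C)OCC[C@H]1C(=C)CC[C@H]2[C@](C)(CO[Si](c3ccccc3)(c3ccccc3)C(C)(C)C)[C@@H](O)CC[C@]12C | intermediate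
21 | O-3 imidazole-1-carbothioate of 20 | CC(C)(C)[Si](C)(C)OCC[C@H]1C(=C)CC[C@H]2[C@](C)(CO[Si](c3ccccc3)(c3ccccc3)C(C)(C)C)[C@@H](OC(=S)n3ccnc3)CC[C@]12C | intermediate
22 | (4R,5R,9S,10R)-12-[(tert-butyldimethylsilyl)oxy]-18-[(tert-butyldiphenylsilyl)oxy]-13,14,15,16-tetranorlabd-8(17)-ene | CC(C)(C)[Si](C)(C)OCC[C@H]1C(=C)CC[C@H]2[C@](C)(CO[Si](c3ccccc3)(c3ccccc3)C(C)(C)C)CCC[C@]12C | intermediate
23 | (4R,5R,9S,10R)-18-[(tert-butyldiphenylsilyl)oxy]-13,14,15,16-tetranorlabd-8(17)-en-12-ol | OCC[C@H]1C(=C)CC[C@H]2[C@](C)(CO[Si](c3ccccc3)(c3ccccc3)C(C)(C)C)CCC[C@]12C | intermediate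
24 | (4R,5R,9S,10R)-18-[(tert-butyldiphenylsilyl)oxy]-13,14,15,16-tetranorlabd-8(17)-en-12-al | O=CC[C@H]1C(=C)CC[C@H]2[C@](C)(CO[Si](c3ccccc3)(c3ccccc3)C(C)(C)C)CCC[C@]12C | intermediate
25 | 2-(triphenylphosphoranylidene)propanal | CC(C=O)=P(c1ccccc1)(c1ccccc1)c1ccccc1 | starting material
26 | (12E)-18-[(tert-butyldiphenylsilyl)oxy]-15-norlabda-8(17),12-dien-14-al | O=C/C(C)=C/C[C@H]1C(=C)CC[C@H]2[C@](C)(CO[Si](c3ccccc3)(c3ccccc3)C(C)(C)C)CCC[C@]12C | intermediate
27 | methyltriphenylphosphonium bromide | C[P+](c1ccccc1)(c1ccccc1)c1ccccc1.[Br-] | starting material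
28 | methylenetriphenylphosphorane | C=P(c1ccccc1)(c1ccccc1)c1ccccc1 | intermediate (not isolated)
29 | (12E)-18-[(tert-butyldiphenylsilyl)oxy]labda-8(17),12,14-triene | C=C/C(C)=C/C[C@H]1C(=C)CC[C@H]2[C@](C)(CO[Si](c3ccccc3)(c3ccccc3)C(C)(C)C)CCC[C@]12C | intermediate
30 | trans-(14R,14′R) head-to-head cyclobutane dimer of 29 | C=C1CC[C@H]2[C@](C)(CO[Si](c3ccccc3)(c3ccccc3)C(C)(C)C)CCC[C@]2(C)[C@H]1C/C=C(\C)[C@@H]1CC[C@H]1/C(C)=C/C[C@H]1C(=C)CC[C@H]2[C@](C)(CO[Si](c3ccccc3)(c3ccccc3)C(C)(C)C)CCC[C@]12C | intermediate
31 | cis-(14S,12′S)-cyclohexene dimer, 18,18′-bis-O-tert-butyldiphenylsilyl ether of the target | C=C1CC[C@H]2[C@](C)(CO[Si](c3ccccc3)(c3ccccc3)C(C)(C)C)CCC[C@]2(C)[C@H]1C/C=C(\C)[C@H]1CCC=C(C)[C@H]1C[C@H]1C(=C)CC[C@H]2[C@](C)(CO[Si](c3ccccc3)(c3ccccc3)C(C)(C)C)CCC[C@]12C | intermediate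
32 | CNP0194625.1 | C=C1CC[C@H]2[C@](C)(CO)CCC[C@]2(C)[C@H]1C/C=C(\C)[C@H]1CCC=C(C)[C@H]1C[C@H]1C(=C)CC[C@H]2[C@](C)(CO)CCC[C@]12C | target

## Step count and least certain steps

Total step count: 20. Longest linear sequence: 20 steps (from 1 and 2 to 32); every other partner is bought.

**Step 18 (key step).** The most likely failure is erosion of the C12=C13 geometry. The diene triplet relaxes by twisting about a double bond, so 29 drifts toward an E/Z photostationary mixture, and the diradical can relax into either allyl geometry, which spreads the dimers over E,E, E,Z and Z,Z forms. Next in likelihood are slow bimolecular capture at this molecular size and diversion of the diradical into six-membered-ring and cis-cyclobutane products. Partial conversion, recycling and high concentration are the built-in countermeasures. Fallback: go from 29 directly to 31 by thermal Diels–Alder dimerisation (neat or ca. 2 M in PhMe, BHT, 150–170 °C), in which the C12′–C15′ diene of one molecule adds to the C14=C15 vinyl group of another. The substituent on C12′ directs the orientation that gives C14–C12′ and C15–C15′, no excited state is involved so the alkene geometry is kept, and endo/exo and facial isomers are separated as in the main route. This fallback makes no new compound (F0).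

**Step 19.** The most likely failure is lack of selectivity in the reclosure: the diradical has no reason to prefer cis over trans or one face over the other. Part of the material can also return to 29 by cleavage of C15–C15′, or reach an eight-membered ring after closure to the cis-cyclobutane and [3,3] shift. Fallback: go from 30 to 31 with Ni(cod)2 and a triaryl phosphite, P(O-2-PhC6H4)3, in PhMe at 40–60 °C. Zerovalent nickel inserts into the doubly allylic C14–C14′ bond to give a bis(η3-allyl)nickel intermediate, the species of nickel-catalysed diene cyclodimerisation, and reductive elimination between C14 and C12′ closes the cyclohexene. The metal holds both allyl units on one face, which favours cis, and chiral phosphite or phosphoramidite ligands can then be screened for facial preference. The silyl ethers of 30 are what allow this, since free hydroxyls would protonate the allylnickel intermediate. This fallback makes no new compound (F0).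

**Step 11.** The most likely failure is capture of the C8 cation by the C12 silyl ether oxygen (closure to the 8,12-ether with loss of the silyl group) in competition with loss of the trimethylsilyl group. The second is arrest after ring A, or opening of the epoxide at C3, because the silyloxymethyl group lowers the stability of positive charge at C4. Fallback: change the group at C12 to an ester before the cyclisation. From 19, HF·pyridine/pyridine (THF, 0 °C) removes the primary alkyl silyl ether to give the epoxy alcohol F1; Ac2O/pyridine gives the acetate F2; MeAlCl2 (CH2Cl2, −78 °C) gives the bicyclic hydroxy acetate F3; 1,1′-thiocarbonyldiimidazole gives the thiocarbonylimidazolide F4; Bu3SnH/AIBN gives the deoxygenated acetate F5; and K2CO3/MeOH returns to the route at 23.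

**Step 2.** The most likely failure is protodesilylation of the allylsilane by the carboxylic acid catalyst at 135 °C, or acid-promoted ionisation of the allylic alcohol. Fallback: Eschenmoser–Claisen rearrangement under neutral conditions. From 4, N,N-dimethylacetamide dimethyl acetal (xylene, 140 °C) gives the dimethylamide F6 with the same chair-controlled geometry, and Cp2Zr(H)Cl (THF, rt) reduces the amide to the aldehyde, returning at 8.

**Step 16.** The most likely failure is sluggish condensation of the formyl-stabilised ylide, or further reaction of the product enal with a second ylide (chain extension). Fallback: the classical three-operation sequence. From 24, Horner–Wadsworth–Emmons reaction with 14 (NaH, THF) gives the (E)-ester F7, iBu2AlH gives the allylic alcohol F8, and MnO2 (CH2Cl2) oxidises it, returning at 26.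

## Further compounds

F0 | step 18 | none | none
F0 | step 19 | none | none
F1 | step 11 | (3Z,7E)-10-[(2S,3S)-3-{[(tert-butyldiphenylsilyl)oxy]methyl}-3-methyloxiran-2-yl]-8-methyl-4-[(trimethylsilyl)methyl]deca-3,7-dien-1-ol | CC(C)(C)[Si](OC[C@]1(C)O[C@H]1CC/C(C)=C/CC/C(C[Si](C)(C)C)=C/CCO)(c1ccccc1)c1ccccc1
F2 | step 11 | acetate of F1 | CC(C)(C)[Si](OC[C@]1(C)O[C@H]1CC/C(C)=C/CC/C(C[Si](C)(C)C)=C/CCOC(C)=O)(c1ccccc1)c1ccccc1
F3 | step 11 | (3S,4R,5R,9S,10R)-12-acetoxy-18-[(tert-butyldiphenylsilyl)oxy]-13,14,15,16-tetranorlabd-8(17)-en-3-ol | CC(=O)OCC[C@H]1C(=C)CC[C@H]2[C@](C)(CO[Si](c3ccccc3)(c3ccccc3)C(C)(C)C)[C@@H](O)CC[C@]12C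
F4 | step 11 | O-3 imidazole-1-carbothioate of F3 | CC(=O)OCC[C@H]1C(=C)CC[C@H]2[C@](C)(CO[Si](c3ccccc3)(c3ccccc3)C(C)(C)C)[C@@H](OC(=S)n3ccnc3)CC[C@]12C
F5 | step 11 | (4R,5R,9S,10R)-12-acetoxy-18-[(tert-butyldiphenylsilyl)oxy]-13,14,15,16-tetranorlabd-8(17)-ene | CC(=O)OCC[C@H]1C(=C)CC[C@H]2[C@](C)(CO[Si](c3ccccc3)(c3ccccc3)C(C)(C)C)CCC[C@]12C
F6 | step 2 | (4Z)-7-[(tert-butyldimethylsilyl)oxy]-N,N-dimethyl-4-[(trimethylsilyl)methyl]hept-4-enamide | CN(C)C(=O)CC/C(C[Si](C)(C)C)=C/CCO[Si](C)(C)C(C)(C)C
F7 | step 16 | ethyl (12E)-18-[(tert-butyldiphenylsilyl)oxy]-15-norlabda-8(17),12-dien-14-oate | CCOC(=O)/C(C)=C/C[C@H]1C(=C)CC[C@H]2[C@](C)(CO[Si](c3ccccc3)(c3ccccc3)C(C)(C)C)CCC[C@]12C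
F8 | step 16 | (12E)-18-[(tert-butyldiphenylsilyl)oxy]-15-norlabda-8(17),12-dien-14-ol | OC/C(C)=C/C[C@H]1C(=C)CC[C@H]2[C@](C)(CO[Si](c3ccccc3)(c3ccccc3)C(C)(C)C)CCC[C@]12C
A1 | alternative 1 | (3Z)-3-[(tert-butyldimethylsilyl)oxy]penta-1,3-diene | C=C/C(O[Si](C)(C)C(C)(C)C)=C/C
A2 | alternative 1 | (5R)-5-[(1R,2S,5R)-menthyloxy]furan-2(5H)-one | O=C1C=C[C@H](O[C@@H]2C[C@H](C)CC[C@H]2C(C)C)O1
A3 | alternative 1 | cis-fused ring C lactone acetal with C14′ silyl enol ether | O=C1O[C@@H](O[C@@H]3C[C@H](C)CC[C@H]3C(C)C)[C@@H]2[C@H](C)C(O[Si](C)(C)C(C)(C)C)=CC[C@H]12
A4 | alternative 2 | ring C bis(epoxy allylsilane) with two (2S,3S)-epoxide arms | CC(C)(C)[Si](C)(C)OC[C@]1(C)O[C@H]1CC/C(C)=C/CC/C(C[Si](C)(C)C)=C/C/C=C(\C)[C@H]2CCC=C(C)[C@H]2C/C=C(C[Si](C)(C)C)/CC/C=C(\C)CC[C@@H]1O[C@@]1(C)CO[Si](C)(C)C(C)(C)C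
A5 | alternative 2 | 3,3′-dihydroxy target as its 18,18′-bis(tert-butyldimethylsilyl) ether | C=C1CC[C@H]2[C@](C)(CO[Si](C)(C)C(C)(C)C)[C@@H](O)CC[C@]2(C)[C@H]1C/C=C(\C)[C@H]1CCC=C(C)[C@H]1C[C@H]1C(=C)CC[C@H]2[C@](C)(CO[Si](C)(C)C(C)(C)C)[C@@H](O)CC[C@]12C
A6 | alternative 3 | (6R)-6-[(E)-alkenyl] δ-lactone carrying the second decalin (C14′ carbinol) | O=C1CCC[C@@H](O1)/C(C)=C/C[C@H]1C(=C)CC[C@H]2[C@](C)(CO[Si](C)(C)C(C)(C)C)CCC[C@]12C
A7 | alternative 3 | cis ring C carboxylic acid carrying the second decalin | OC(=O)[C@H]1CCC=C(C)[C@H]1C[C@H]1C(=C)CC[C@H]2[C@](C)(CO[Si](C)(C)C(C)(C)C)CCC[C@]12C
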